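**Plan**
- Retrosynthesis: the lactone C4–O bond is cut first (iodolactonisation, then C5–I reduction), leaving a C4=C5 alkene and a C3 acetic acid arm. C4=C5 is then cut by ring-closing metathesis, the peroxide C3–O bond by an SN2 union, and the C6–O bond by perhydrolysis of an epoxide.
- Enabling feature: in the 1,2-dioxane ring (O1–O2–C3–C4–C5–C6), C4–C5 is the only ring bond that touches neither peroxide-bearing carbon (C3, C6). C4 also carries the lactone oxygen, so this bond can be made as an alkene and oxygenated afterwards.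
- Forward: aryl–chain coupling and carboalumination build the C5–C6 fragment; the peroxide union joins it to the C1–C4 fragment; metathesis closes the dioxine ring; iodolactonisation closes the lactone ring.
- Stereochemistry: C6 comes from Sharpless epoxidation followed by invertive perhydrolysis. C3 comes from Sharpless kinetic resolution followed by invertive SN2. C4 is relayed from C3, because the tethered carboxylate can only close a cis-fused γ-lactone.

Key step: step 15

Remark: locants C1–C6 follow plakortolide numbering (C1 lactone carbonyl, C3 peroxy CH, C4 lactone-bearing carbon, C6 quaternary peroxy carbon); the acid-catalysed opening of the tertiary epoxide carbon by H2O2 is assumed to go with inversion.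

**Step 1**
Reactants: 1 4-bromophenol
Product: 2 (4-bromophenoxy)triisopropylsilane
Conditions: TIPSCl, imidazole, DMF, rt
Reagents that add atoms: chlorotriisopropylsilane, CC(C)[Si](Cl)(C(C)C)C(C)C
Why: Imidazole-promoted silylation of a phenol; the bulky TIPS ether is chosen because it should withstand the Grignard, peroxide-anion and ylide steps and leave with buffered fluoride at the end.

**Step 2**
Reactants: 3 undec-10-yn-1-ol
Product: 4 undec-10-yn-1-yl 4-methylbenzenesulfonate
Conditions: TsCl, Et3N, DMAP (cat.), CH2Cl2, 0 °C → rt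
Reagents that add atoms: 4-methylbenzenesulfonyl chloride, Cc1ccc(S(=O)(=O)Cl)cc1
Why: Sulfonylation of a primary alcohol gives the electrophile for the copper-catalysed coupling and leaves the alkyne untouched.

**Step 3**
Reactants: 2 (4-bromophenoxy)triisopropylsilane; 4 undec-10-yn-1-yl 4-methylbenzenesulfonate
Product: 8 triisopropyl[4-(undec-10-yn-1-yl)phenoxy]silane, via arylmagnesium bromide 5 (not isolated), via tosylate bromomagnesium acetylide 6 (not isolated), via coupled bromomagnesium acetylide 7 (not isolated)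
Conditions: 2, Mg, THF, reflux; 4, EtMgBr (1.05 equiv), THF, 0 °C → rt; combine, Li2CuCl4 (3 mol %), THF, −10 °C → rt; aq. NH4Cl
Reagents that add atoms: none
Why: Copper-catalysed Kochi-type sp3–sp2 coupling of an aryl Grignard reagent with a primary tosylate; the acetylenic hydrogen is removed beforehand with EtMgBr, the acetylide is a ligand that copper does not transfer, and the C–H returns on quench.

**Step 4**
Reactants: 8 triisopropyl[4-(undec-10-yn-1-yl)phenoxy]silane
Product: 11 (2E)-3-methyl-12-{4-[(triisopropylsilyl)oxy]phenyl}dodec-2-en-1-ol, via alkenyldimethylalane 9 (not isolated), via lithium alkenylaluminate 10 (not isolated)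
Conditions: AlMe3 (2.5 equiv), Cp2ZrCl2 (0.25 equiv), CH2Cl2, 0 °C → rt; evaporate; n-BuLi, THF–hexane, −78 °C; (CH2O)n, −78 °C → rt; aq. potassium sodium tartrate
Reagents that add atoms: trimethylaluminium, C[Al](C)C; paraformaldehyde (as formaldehyde), C=O
Why: Zirconium-catalysed Negishi carboalumination adds methyl and aluminium syn across the terminal alkyne with methyl on the internal carbon, and the derived alanate attacks formaldehyde with retention, so the (E)-trisubstituted allylic alcohol should result.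

**Step 5**
Reactants: 11 (2E)-3-methyl-12-{4-[(triisopropylsilyl)oxy]phenyl}dodec-2-en-1-ol
Product: 12 [(2S,3S)-3-methyl-3-(9-{4-[(triisopropylsilyl)oxy]phenyl}nonyl)oxiran-2-yl]methanol
Conditions: Ti(OiPr)4 (10 mol %), L-(+)-DIPT (12 mol %), t-BuOOH, 4 Å MS, CH2Cl2, −20 °C
Reagents that add atoms: tert-butyl hydroperoxide, CC(C)(C)OO
Why: Sharpless asymmetric epoxidation; with L-(+)-DIPT an (E)-3,3-disubstituted allylic alcohol of the geraniol type gives the (2S,3S)-epoxy alcohol, which fixes the future C6 one inversion ahead.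

**Step 6**
Reactants: 12 [(2S,3S)-3-methyl-3-(9-{4-[(triisopropylsilyl)oxy]phenyl}nonyl)oxiran-2-yl]methanol
Product: 13 (2S,3R)-3-hydroperoxy-3-methyl-12-{4-[(triisopropylsilyl)oxy]phenyl}dodecane-1,2-diol
Conditions: H2O2 (anhydrous, in Et2O, excess), H3PMo12O40 (2 mol %), Et2O, rt
Reagents that add atoms: hydrogen peroxide, OO
Why: Acid-catalysed perhydrolysis of an epoxide, an addition without co-product: H2O2 should open the activated oxirane at the tertiary carbon (the CH next to CH2OH is inductively deactivated) with inversion, giving the (R)-hydroperoxide at C6, while the neighbouring carbinol configuration is erased in step 13.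

**Step 7**
Reactants: 14 propane-1,3-diol
Product: 15 3-[(4-methoxybenzyl)oxy]propan-1-ol
Conditions: NaH, PMBCl, Bu4NI (cat.), THF, 0 °C → rt; 14 in threefold excess
Reagents that add atoms: 4-methoxybenzyl chloride, COc1ccc(CCl)cc1
Why: Williamson monoetherification; the excess of the symmetrical diol keeps bis-alkylation low.

**Step 8**
Reactants: 15 3-[(4-methoxybenzyl)oxy]propan-1-ol
Product: 16 3-[(4-methoxybenzyl)oxy]propanal
Conditions: TEMPO (10 mol %), PhI(OAc)2, CH2Cl2, rt
Reagents that add atoms: none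
Why: TEMPO/PhI(OAc)2 oxidation stops at the aldehyde under near-neutral conditions, which avoids β-elimination of the 4-methoxybenzyloxy group.

**Step 9**
Reactants: 16 3-[(4-methoxybenzyl)oxy]propanal; 17 isopropenylmagnesium bromide
Product: 18 rac-5-[(4-methoxybenzyl)oxy]-2-methylpent-1-en-3-ol
Conditions: 17 (THF solution), THF, −78 → 0 °C; aq. NH4Cl
Reagents that add atoms: none
Why: Grignard 1,2-addition of the alkenylmagnesium reagent to the aldehyde gives the racemic secondary allylic alcohol for the resolution.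

**Step 10**
Reactants: 18 rac-5-[(4-methoxybenzyl)oxy]-2-methylpent-1-en-3-ol
Product: 19 (3R)-5-[(4-methoxybenzyl)oxy]-2-methylpent-1-en-3-ol
Conditions: Ti(OiPr)4 (20 mol %), L-(+)-DIPT (25 mol %), t-BuOOH (0.6 equiv), 4 Å MS, CH2Cl2, −20 °C; stopped a little past half conversion
Reagents that add atoms: none
Why: Sharpless kinetic resolution; with L-(+)-DIPT the (S)-enantiomer of a secondary allylic alcohol is epoxidised much faster, so the unreacted (R)-alcohol should be recovered in high enantiomeric purity.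

**Step 11**
Reactants: 19 (3R)-5-[(4-methoxybenzyl)oxy]-2-methylpent-1-en-3-ol
Product: 20 (3R)-5-[(4-methoxybenzyl)oxy]-2-methylpent-1-en-3-yl methanesulfonate
Conditions: Ms2O, Et3N, CH2Cl2, −30 °C; cold work-up, used at once
Reagents that add atoms: methanesulfonic anhydride, CS(=O)(=O)OS(C)(=O)=O
Why: O-Sulfonylation with retention at carbon; the anhydride is used so that no chloride is present to form an allylic chloride.

**Step 12**
Reactants: 13 (2S,3R)-3-hydroperoxy-3-methyl-12-{4-[(triisopropylsilyl)oxy]phenyl}dodecane-1,2-diol; 20 (3R)-5-[(4-methoxybenzyl)oxy]-2-methylpent-1-en-3-yl methanesulfonate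
Product: 21 (2S,3R)-3-({(3S)-5-[(4-methoxybenzyl)oxy]-2-methylpent-1-en-3-yl}peroxy)-3-methyl-12-{4-[(triisopropylsilyl)oxy]phenyl}dodecane-1,2-diol
Conditions: 13, KOtBu (1.0 equiv), 18-crown-6, THF, −20 °C; then 20 (1.3 equiv) in DMF, −20 → 0 °C
Reagents that add atoms: none
Why: Williamson-type SN2 O-alkylation of an alkylperoxide anion (an α-effect nucleophile, several pKa units more acidic than the diol hydroxyls) by the secondary allylic mesylate; backside attack inverts C3 to the (S) configuration of the target.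

**Step 13**
Reactants: 21 (2S,3R)-3-({(3S)-5-[(4-methoxybenzyl)oxy]-2-methylpent-1-en-3-yl}peroxy)-3-methyl-12-{4-[(triisopropylsilyl)oxy]phenyl}dodecane-1,2-diol
Product: 22 (2R)-2-({(3S)-5-[(4-methoxybenzyl)oxy]-2-methylpent-1-en-3-yl}peroxy)-2-methyl-11-{4-[(triisopropylsilyl)oxy]phenyl}undecanal
Conditions: NaIO4, NaHCO3, THF/H2O, 0 °C → rt
Reagents that add atoms: none
Why: Periodate glycol cleavage (Malaprade reaction) is selective for the 1,2-diol and leaves the dialkyl peroxide, alkene and ethers alone; the new aldehyde has a quaternary α-carbon and cannot epimerise.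

**Step 14**
Reactants: 22 (2R)-2-({(3S)-5-[(4-methoxybenzyl)oxy]-2-methylpent-1-en-3-yl}peroxy)-2-methyl-11-{4-[(triisopropylsilyl)oxy]phenyl}undecanal
Product: 23 triisopropyl{4-[(10R)-10-methyl-10-({(3S)-5-[(4-methoxybenzyl)oxy]-2-methylpent-1-en-3-yl}peroxy)dodec-11-en-1-yl]phenoxy}silane
Conditions: Ph3PCH3Br, KN(SiMe3)2, THF, 0 °C; then 22, −78 → 0 °C
Reagents that add atoms: methyltriphenylphosphonium bromide, C[P+](c1ccccc1)(c1ccccc1)c1ccccc1.[Br-]
Why: Wittig methylenation of a non-enolisable aldehyde with a lithium-free ylide at low temperature, where carbonyl addition should be much faster than base-induced cleavage of the dialkyl peroxide.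

**Step 15**
Reactants: 23 triisopropyl{4-[(10R)-10-methyl-10-({(3S)-5-[(4-methoxybenzyl)oxy]-2-methylpent-1-en-3-yl}peroxy)dodec-11-en-1-yl]phenoxy}silane
Product: 24 (3S,6R)-3-{2-[(4-methoxybenzyl)oxy]ethyl}-4,6-dimethyl-6-(9-{4-[(triisopropylsilyl)oxy]phenyl}nonyl)-3,6-dihydro-1,2-dioxine
Conditions: second-generation Hoveyda–Grubbs catalyst (H2IMes)Cl2Ru=CH(C6H4-2-OiPr) (5–10 mol %), CH2Cl2 (2 mM), 40 °C, argon purge
Reagents that add atoms: none
Why: Proposed new method: the ruthenium alkylidene should load onto the monosubstituted vinyl group (future C5), add across the C4 isopropenyl alkene to a ruthenacyclobutane and cyclorevert to the trisubstituted C4=C5 alkene while ethylene leaves. The closest known reactions are ring-closing metathesis of N-allyl-O-allyl hydroxylamines to 3,6-dihydro-1,2-oxazines and cross-metathesis of allylic dialkyl peroxides, which show that a weak heteroatom–heteroatom bond next to the reacting alkenes survives ruthenium carbenes. The 3,6-dihydro-1,2-dioxine closes as a six-membered ring in the ring-closing-metathesis mode (intramolecular [2+2] cycloaddition and cycloreversion between two terminal alkenes), helped by the gauche C–O–O–C arrangement that holds both alkenes within reach. No stereocentre is formed, and C3 and C6 are untouched because no bond to either is broken. The step needs chemoselectivity for metathesis over O–O cleavage or double-bond migration toward C3–H, and ring closure over oligomerisation; a phosphine-free catalyst, high dilution and a 1,1-disubstituted partner that does not homodimerise should secure both.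

**Step 16**
Reactants: 24 (3S,6R)-3-{2-[(4-methoxybenzyl)oxy]ethyl}-4,6-dimethyl-6-(9-{4-[(triisopropylsilyl)oxy]phenyl}nonyl)-3,6-dihydro-1,2-dioxine
Product: 25 2-[(3S,6R)-4,6-dimethyl-6-(9-{4-[(triisopropylsilyl)oxy]phenyl}nonyl)-3,6-dihydro-1,2-dioxin-3-yl]ethan-1-ol
Conditions: DDQ, CH2Cl2/pH 7 buffer, 0 °C
Reagents that add atoms: none
Why: Oxidative cleavage of the 4-methoxybenzyl ether by DDQ in buffered medium, which should not touch the peroxide, the trisubstituted alkene or the aryl silyl ether and avoids base at the labile C3–H.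

**Step 17**
Reactants: 25 2-[(3S,6R)-4,6-dimethyl-6-(9-{4-[(triisopropylsilyl)oxy]phenyl}nonyl)-3,6-dihydro-1,2-dioxin-3-yl]ethan-1-ol
Product: 26 [(3S,6R)-4,6-dimethyl-6-(9-{4-[(triisopropylsilyl)oxy]phenyl}nonyl)-3,6-dihydro-1,2-dioxin-3-yl]acetic acid
Conditions: TEMPO (20 mol %), PhI(OAc)2 (2.5 equiv), MeCN/H2O (1:1), rt
Reagents that add atoms: water, O
Why: TEMPO/PhI(OAc)2 oxidation in aqueous acetonitrile carries the primary alcohol through the aldehyde hydrate to the acid under mildly acidic conditions that spare the O–O bond and avoid β-elimination of the peroxide.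

**Step 18**
Reactants: 26 [(3S,6R)-4,6-dimethyl-6-(9-{4-[(triisopropylsilyl)oxy]phenyl}nonyl)-3,6-dihydro-1,2-dioxin-3-yl]acetic acid
Product: 27 (3R,4S,4aR,7aS)-4-iodo-3,4a-dimethyl-3-(9-{4-[(triisopropylsilyl)oxy]phenyl}nonyl)tetrahydrofuro[3,2-c][1,2]dioxin-6(3H)-one (iodine on C5, anti to the lactone oxygen)
Conditions: I2, NaHCO3, MeCN, 0 °C, dark; aq. Na2S2O3
Reagents that add atoms: iodine, II
Why: Iodolactonisation: the carboxylate attacks the iodonium ion 5-exo-trig at the more substituted C4 from the face of the C3 acetic acid arm (anti addition), which can only give the cis-fused γ-lactone and so sets C4 from C3; the C5 iodide is temporary.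

**Step 19**
Reactants: 27 (3R,4S,4aR,7aS)-4-iodo-3,4a-dimethyl-3-(9-{4-[(triisopropylsilyl)oxy]phenyl}nonyl)tetrahydrofuro[3,2-c][1,2]dioxin-6(3H)-one
Product: 28 (3R,4aS,7aS)-3,4a-dimethyl-3-(9-{4-[(triisopropylsilyl)oxy]phenyl}nonyl)tetrahydrofuro[3,2-c][1,2]dioxin-6(3H)-one
Conditions: Bu3SnH, AIBN (cat.), benzene, 70 °C
Reagents that add atoms: none
Why: Radical-chain dehalogenation with tin hydride; iodine abstraction and hydrogen transfer to the secondary C5 radical are fast, the in-ring O–O bond is poorly aligned for intramolecular attack, and this iodolactonisation–reduction pair is established on 3,6-dihydro-1,2-dioxin-3-ylacetic acids.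

**Step 20**
Reactants: 28 (3R,4aS,7aS)-3,4a-dimethyl-3-(9-{4-[(triisopropylsilyl)oxy]phenyl}nonyl)tetrahydrofuro[3,2-c][1,2]dioxin-6(3H)-one
Product: 29 plakortolide F, (3R,4aS,7aS)-3-[9-(4-hydroxyphenyl)nonyl]-3,4a-dimethyltetrahydrofuro[3,2-c][1,2]dioxin-6(3H)-one
Conditions: Bu4NF, AcOH (1:1), THF, 0 °C
Reagents that add atoms: none
Why: Fluoride cleavage of the aryl silyl ether, buffered with acetic acid so that the β-peroxy lactone is not exposed to base that could trigger elimination across C2–C3.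

**Compound list**
1 | 4-bromophenol | Oc1ccc(Br)cc1 | starting material
2 | (4-bromophenoxy)triisopropylsilane | CC(C)[Si](Oc1ccc(Br)cc1)(C(C)C)C(C)C | intermediate
3 | undec-10-yn-1-ol | C#CCCCCCCCCCO | starting material
4 | undec-10-yn-1-yl 4-methylbenzenesulfonate | C#CCCCCCCCCCOS(=O)(=O)c1ccc(C)cc1 | intermediate
5 | {4-[(triisopropylsilyl)oxy]phenyl}magnesium bromide | CC(C)[Si](Oc1ccc([Mg]Br)cc1)(C(C)C)C(C)C | intermediate (not isolated)
6 | bromo[11-(tosyloxy)undec-1-yn-1-yl]magnesium | Br[Mg]C#CCCCCCCCCCOS(=O)(=O)c1ccc(C)cc1 | intermediate (not isolated)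
7 | bromo(11-{4-[(triisopropylsilyl)oxy]phenyl}undec-1-yn-1-yl)magnesium | Br[Mg]C#CCCCCCCCCCc1ccc(O[Si](C(C)C)(C(C)C)C(C)C)cc1 | intermediate (not isolated)
8 | triisopropyl[4-(undec-10-yn-1-yl)phenoxy]silane | C#CCCCCCCCCCc1ccc(O[Si](C(C)C)(C(C)C)C(C)C)cc1 | intermediate
9 | dimethyl[(1E)-2-methyl-11-{4-[(triisopropylsilyl)oxy]phenyl}undec-1-en-1-yl]alumane | C[Al](C)/C=C(\C)CCCCCCCCCc1ccc(O[Si](C(C)C)(C(C)C)C(C)C)cc1 | intermediate (not isolated)
10 | lithium butyl(dimethyl)[(1E)-2-methyl-11-{4-[(triisopropylsilyl)oxy]phenyl}undec-1-en-1-yl]aluminate | [Li+].CCCC[Al-](C)(C)/C=C(\C)CCCCCCCCCc1ccc(O[Si](C(C)C)(C(C)C)C(C)C)cc1 | intermediate (not isolated)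
11 | (2E)-3-methyl-12-{4-[(triisopropylsilyl)oxy]phenyl}dodec-2-en-1-ol | OC/C=C(\C)CCCCCCCCCc1ccc(O[Si](C(C)C)(C(C)C)C(C)C)cc1 | intermediate
12 | [(2S,3S)-3-methyl-3-(9-{4-[(triisopropylsilyl)oxy]phenyl}nonyl)oxiran-2-yl]methanol | OC[C@@H]1O[C@@]1(C)CCCCCCCCCc2ccc(O[Si](C(C)C)(C(C)C)C(C)C)cc2 | intermediate
13 | (2S,3R)-3-hydroperoxy-3-methyl-12-{4-[(triisopropylsilyl)oxy]phenyl}dodecane-1,2-diol | C[C@@](OO)(CCCCCCCCCc1ccc(O[Si](C(C)C)(C(C)C)C(C)C)cc1)[C@@H](O)CO | intermediate
14 | propane-1,3-diol | OCCCO | starting material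
15 | 3-[(4-methoxybenzyl)oxy]propan-1-ol | OCCCOCc1ccc(OC)cc1 | intermediate
16 | 3-[(4-methoxybenzyl)oxy]propanal | O=CCCOCc1ccc(OC)cc1 | intermediate
17 | isopropenylmagnesium bromide | C=C(C)[Mg]Br | starting material
18 | rac-5-[(4-methoxybenzyl)oxy]-2-methylpent-1-en-3-ol | C=C(C)C(O)CCOCc1ccc(OC)cc1 | intermediate
19 | (3R)-5-[(4-methoxybenzyl)oxy]-2-methylpent-1-en-3-ol | C=C(C)[C@H](O)CCOCc1ccc(OC)cc1 | intermediate
20 | (3R)-5-[(4-methoxybenzyl)oxy]-2-methylpent-1-en-3-yl methanesulfonate | CS(=O)(=O)O[C@H](CCOCc1ccc(OC)cc1)C(C)=C | intermediate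
21 | (2S,3R)-3-({(3S)-5-[(4-methoxybenzyl)oxy]-2-methylpent-1-en-3-yl}peroxy)-3-methyl-12-{4-[(triisopropylsilyl)oxy]phenyl}dodecane-1,2-diol | C[C@@](OO[C@@H](CCOCc1ccc(OC)cc1)C(C)=C)(CCCCCCCCCc1ccc(O[Si](C(C)C)(C(C)C)C(C)C)cc1)[C@@H](O)CO | intermediate
22 | (2R)-2-({(3S)-5-[(4-methoxybenzyl)oxy]-2-methylpent-1-en-3-yl}peroxy)-2-methyl-11-{4-[(triisopropylsilyl)oxy]phenyl}undecanal | C[C@@](OO[C@@H](CCOCc1ccc(OC)cc1)C(C)=C)(CCCCCCCCCc1ccc(O[Si](C(C)C)(C(C)C)C(C)C)cc1)C=O | intermediate
23 | triisopropyl{4-[(10R)-10-methyl-10-({(3S)-5-[(4-methoxybenzyl)oxy]-2-methylpent-1-en-3-yl}peroxy)dodec-11-en-1-yl]phenoxy}silane | C=C[C@@](C)(CCCCCCCCCc1ccc(O[Si](C(C)C)(C(C)C)C(C)C)cc1)OO[C@@H](CCOCc1ccc(OC)cc1)C(C)=C | intermediate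
24 | (3S,6R)-3-{2-[(4-methoxybenzyl)oxy]ethyl}-4,6-dimethyl-6-(9-{4-[(triisopropylsilyl)oxy]phenyl}nonyl)-3,6-dihydro-1,2-dioxine | C[C@@]1(CCCCCCCCCc2ccc(O[Si](C(C)C)(C(C)C)C(C)C)cc2)C=C(C)[C@H](CCOCc2ccc(OC)cc2)OO1 | intermediate
25 | 2-[(3S,6R)-4,6-dimethyl-6-(9-{4-[(triisopropylsilyl)oxy]phenyl}nonyl)-3,6-dihydro-1,2-dioxin-3-yl]ethan-1-ol | C[C@@]1(CCCCCCCCCc2ccc(O[Si](C(C)C)(C(C)C)C(C)C)cc2)C=C(C)[C@H](CCO)OO1 | intermediate
26 | [(3S,6R)-4,6-dimethyl-6-(9-{4-[(triisopropylsilyl)oxy]phenyl}nonyl)-3,6-dihydro-1,2-dioxin-3-yl]acetic acid | C[C@@]1(CCCCCCCCCc2ccc(O[Si](C(C)C)(C(C)C)C(C)C)cc2)C=C(C)[C@H](CC(=O)O)OO1 | intermediate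
27 | (3R,4S,4aR,7aS)-4-iodo-3,4a-dimethyl-3-(9-{4-[(triisopropylsilyl)oxy]phenyl}nonyl)tetrahydrofuro[3,2-c][1,2]dioxin-6(3H)-one | C[C@@]1(CCCCCCCCCc3ccc(O[Si](C(C)C)(C(C)C)C(C)C)cc3)[C@@H](I)[C@]2(C)OC(=O)C[C@@H]2OO1 | intermediate
28 | (3R,4aS,7aS)-3,4a-dimethyl-3-(9-{4-[(triisopropylsilyl)oxy]phenyl}nonyl)tetrahydrofuro[3,2-c][1,2]dioxin-6(3H)-one | C[C@@]1(CCCCCCCCCc3ccc(O[Si](C(C)C)(C(C)C)C(C)C)cc3)C[C@]2(C)OC(=O)C[C@@H]2OO1 | intermediate
29 | plakortolide F, (3R,4aS,7aS)-3-[9-(4-hydroxyphenyl)nonyl]-3,4a-dimethyltetrahydrofuro[3,2-c][1,2]dioxin-6(3H)-one | C[C@@]1(CCCCCCCCCc2ccc(O)cc2)C[C@]2(C)OC(=O)C[C@@H]2OO1 | target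

**Totals**
Total step count: 20.
Longest linear sequence: 14 steps (steps 1, 3–6 and 12–20 from 4-bromophenol; the sequences from undec-10-yn-1-ol and from propane-1,3-diol are equally long).

**Steps most likely to fail**

1. Step 15 (ring-closing metathesis across the peroxide). The ruthenium carbene may be diverted into O–O scission, or be slowed by the hindered isopropenyl partner so that oligomerisation or double-bond migration wins. The fallback builds the dihydrodioxine by singlet-oxygen [4+2] cycloaddition, a known route to this ring system; it sets out from 8 and comes back at 24. Pent-3-yn-1-ol is protected (NaH, PMBCl) as 1-methoxy-4-[(pent-3-yn-1-yloxy)methyl]benzene F1. Hydrozirconation (Cp2ZrHCl, THF, 50 °C) gives chloridobis(cyclopentadienyl){(2E)-5-[(4-methoxybenzyl)oxy]pent-2-en-2-yl}zirconium F2, and iodinolysis (I2) gives 1-({[(3E)-4-iodopent-3-en-1-yl]oxy}methyl)-4-methoxybenzene F3. Alkyne 8 is carboaluminated as in step 4 to alane 9 and coupled in the same flask with F3 (ZnCl2, Pd(PPh3)4 cat., THF) with retention at both alkenes, giving triisopropyl(4-{(10E,12E)-15-[(4-methoxybenzyl)oxy]-10,12-dimethylpentadeca-10,12-dien-1-yl}phenoxy)silane F4. Photooxygenation (O2, tetraphenylporphyrin, visible light, CH2Cl2, 0 °C) adds suprafacially, so the two chains end up cis as in 24. Both enantiomers form, however, so 24 must be separated from (3R,6S)-3-{2-[(4-methoxybenzyl)oxy]ethyl}-4,6-dimethyl-6-(9-{4-[(triisopropylsilyl)oxy]phenyl}nonyl)-3,6-dihydro-1,2-dioxine F5 by preparative chromatography on a chiral stationary phase before step 16. This fallback gives up reagent control of C3 and C6.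

2. Step 12 (peroxide union). SN2′ attack at the terminal methylene, or E2 loss of methanesulfonic acid, may compete with direct displacement by the bulky tertiary peroxide anion. The fallback reverses the roles of the two fragments; it sets out from 20 and comes back at 21, bypassing 13. The small hydroperoxide anion (H2O2, KOH, MeOH, 0 °C) displaces the mesylate with inversion to give 1-({[(3S)-3-hydroperoxy-4-methylpent-4-en-1-yl]oxy}methyl)-4-methoxybenzene F6. F6, used in excess, then opens epoxy alcohol 12 at the tertiary carbon under H3PMo12O40 catalysis in Et2O, the same invertive epoxide perhydrolysis as in step 6, and should give 21 directly.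

3. Step 14 (methylenation of the α-peroxy aldehyde). Deprotonation at C3–H next to the peroxide (Kornblum–DeLaMare-type fragmentation), or attack of the phosphorus ylide on the O–O bond, may outrun olefination. The fallback is a two-stage Peterson olefination; it sets out from 22 and comes back at 23. Addition of Me3SiCH2MgCl with CeCl3 (THF, −78 °C) gives (3R)-3-({(3S)-5-[(4-methoxybenzyl)oxy]-2-methylpent-1-en-3-yl}peroxy)-3-methyl-1-(trimethylsilyl)-12-{4-[(triisopropylsilyl)oxy]phenyl}dodecan-2-ol F7 as a mixture of carbinol epimers. Acid-induced anti-elimination (dilute H2SO4, THF, 0 °C) then gives 23 without any basic or phosphorus reagent.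

**Further compounds**
F1 | step 15 | 1-methoxy-4-[(pent-3-yn-1-yloxy)methyl]benzene | CC#CCCOCc1ccc(OC)cc1
F2 | step 15 | chloridobis(cyclopentadienyl){(2E)-5-[(4-methoxybenzyl)oxy]pent-2-en-2-yl}zirconium | C/C(=C\CCOCc1ccc(OC)cc1)[Zr](Cl)(C1C=CC=C1)C1C=CC=C1
F3 | step 15 | 1-({[(3E)-4-iodopent-3-en-1-yl]oxy}methyl)-4-methoxybenzene | C/C(I)=C\CCOCc1ccc(OC)cc1
F4 | step 15 | triisopropyl(4-{(10E,12E)-15-[(4-methoxybenzyl)oxy]-10,12-dimethylpentadeca-10,12-dien-1-yl}phenoxy)silane | COc1ccc(COCC/C=C(\C)/C=C(\C)CCCCCCCCCc2ccc(O[Si](C(C)C)(C(C)C)C(C)C)cc2)cc1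
F5 | step 15 | (3R,6S)-3-{2-[(4-methoxybenzyl)oxy]ethyl}-4,6-dimethyl-6-(9-{4-[(triisopropylsilyl)oxy]phenyl}nonyl)-3,6-dihydro-1,2-dioxine | C[C@]1(CCCCCCCCCc2ccc(O[Si](C(C)C)(C(C)C)C(C)C)cc2)C=C(C)[C@@H](CCOCc2ccc(OC)cc2)OO1
F6 | step 12 | 1-({[(3S)-3-hydroperoxy-4-methylpent-4-en-1-yl]oxy}methyl)-4-methoxybenzene | OO[C@@H](CCOCc1ccc(OC)cc1)C(C)=C
F7 | step 14 | (3R)-3-({(3S)-5-[(4-methoxybenzyl)oxy]-2-methylpent-1-en-3-yl}peroxy)-3-methyl-1-(trimethylsilyl)-12-{4-[(triisopropylsilyl)oxy]phenyl}dodecan-2-ol | C[C@@](OO[C@@H](CCOCc1ccc(OC)cc1)C(C)=C)(CCCCCCCCCc1ccc(O[Si](C(C)C)(C(C)C)C(C)C)cc1)C(O)C[Si](C)(C)C
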